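The seven-membered ring is disconnected at C7–C8 and C3a–C4 (azulene numbering). A rhodium(II) vinylcarbenoid, generated from a cyclopentenyl diazoacetate, cyclopropanates the vinyl end of 4-methylpenta-1,3-diene and the resulting cis-divinylcyclopropane undergoes Cope rearrangement: one operation closes the cycloheptadiene, brings in the quaternary gem-dimethyl carbon C4 as a diene terminus, sets C3a, and leaves the ester carbon on C8 as the future exocyclic methylene. The feature exploited is the C8(=CH2)–C8a–C3a–C4(CH3)2 edge of the seven-membered ring, where a hindered quaternary–methine bond adjoins the ring fusion. The precursor is a tert-butyl 2-diazo-2-(cyclopent-1-enyl)acetate whose C1 carries the methyl group and the finished diacetoxy δ-lactone.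

Key step: step 15

Remark 1: the target lactone is a six-membered tetrahydro-2H-pyran-2-one, (3S,4R,5R), with 3-OAc and 4-CH2OAc cis and 4-CH2OAc trans to the C5 substituent; the hydroazulene is cis-fused, with 3a-H, 8a-H and the lactone on one face and the C1 methyl on the other.
Remark 2: locants C1–C8a are azulene locants and are used for the same atoms before ring closure; lactone locants are those of pyran-2-one.
Remark 3: the precursor and product of the key step were checked atom by atom against the target and needed no structural correction. The diacetate and the tert-butyl ester are kept because acetates survive carbenoid, heat, TFA and borane, and only this ester can then be removed beside them.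
Remark 4: the catalyst antipode in step 15 is the one that gives the cyclopropane configuration drawn for 27.

Step 1
Reactants: 1 1-(2-methylcyclopent-1-en-1-yl)ethan-1-one
Product: 2 (S)-1-(2-methylcyclopent-1-en-1-yl)ethan-1-ol
Conditions: (R)-Me-CBS (10 mol%), BH3·SMe2, THF, −20 °C; MeOH
Reagents that add atoms: none
Why: Corey–Bakshi–Shibata reduction; the (R)-oxazaborolidine distinguishes the tetrasubstituted alkenyl group from methyl and should give the (S)-carbinol, whose chirality is relayed to C1 in step 3.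

Step 2
Reactants: 2 (S)-1-(2-methylcyclopent-1-en-1-yl)ethan-1-ol; 3 but-3-enoic acid
Product: 4 (S)-1-(2-methylcyclopent-1-en-1-yl)ethyl but-3-enoate
Conditions: DCC, DMAP (5 mol%), CH2Cl2, −10 → 0 °C
Reagents that add atoms: none
Why: Steglich esterification under neutral conditions avoids ionisation of the allylic alcohol, and low temperature with little DMAP keeps the β,γ-alkene out of conjugation.

Step 3
Reactants: 4 (S)-1-(2-methylcyclopent-1-en-1-yl)ethyl but-3-enoate
Product: 7 (2R)-2-[(1S,2E)-2-ethylidene-1-methylcyclopentyl]but-3-enoic acid, via silyl ketene acetal 5 (not isolated), via trimethylsilyl ester 6 (not isolated)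
Conditions: LDA, THF, −78 °C; TMSCl, −78 °C → 50 °C; aq. HCl
Reagents that add atoms: none
Why: Ireland–Claisen rearrangement; LDA in THF should give the E(O)-enolate (vinyl cis to the allylic oxygen), and a chair transition state with the carbinol methyl pseudo-equatorial (the alternative suffers A1,3 strain with the ring methyl) transfers the carbinol chirality to quaternary C1 (S) and sets the adjacent methine (R) in the same [3,3] shift.

Step 4
Reactants: 7 (2R)-2-[(1S,2E)-2-ethylidene-1-methylcyclopentyl]but-3-enoic acid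
Product: 8 (2R)-2-[(1S,2E)-2-ethylidene-1-methylcyclopentyl]but-3-en-1-ol
Conditions: LiAlH4, Et2O, 0 °C → rt; Fieser work-up
Reagents that add atoms: none
Why: Hydride reduction of the carboxylic acid; the carboxylate formed first shields the doubly activated α-hydrogen from epimerisation and alkene migration.

Step 5
Reactants: 8 (2R)-2-[(1S,2E)-2-ethylidene-1-methylcyclopentyl]but-3-en-1-ol; 9 acryloyl chloride
Product: 10 (2R)-2-[(1S,2E)-2-ethylidene-1-methylcyclopentyl]but-3-en-1-yl acrylate
Conditions: Et3N, CH2Cl2, −20 → 0 °C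
Reagents that add atoms: none
Why: O-acylation of a primary alcohol by an acid chloride in the presence of an amine base.

Step 6
Reactants: 10 (2R)-2-[(1S,2E)-2-ethylidene-1-methylcyclopentyl]but-3-en-1-yl acrylate
Product: 11 (5R)-5-[(1S,2E)-2-ethylidene-1-methylcyclopentyl]-5,6-dihydro-2H-pyran-2-one
Conditions: Grubbs II (3 mol%), CH2Cl2 (5 mM), reflux
Reagents that add atoms: none
Why: Ring-closing metathesis of an acrylate onto a monosubstituted alkene gives the α,β-unsaturated δ-lactone; the trisubstituted ethylidene is too hindered to take part.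

Step 7
Reactants: 11 (5R)-5-[(1S,2E)-2-ethylidene-1-methylcyclopentyl]-5,6-dihydro-2H-pyran-2-one; 12 vinylmagnesium bromide
Product: 14 (4S,5R)-5-[(1S,2E)-2-ethylidene-1-methylcyclopentyl]-4-vinyltetrahydro-2H-pyran-2-one, via silyl ketene acetal 13 (not isolated)
Conditions: CuI (20 mol%), TMSCl, THF, −78 → −40 °C; 1 M HCl
Reagents that add atoms: none
Why: Copper-catalysed conjugate addition of a Grignard reagent accelerated by TMSCl; vinyl should add to C4 anti to the bulky C5 substituent, setting the 4,5-trans relationship.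

Step 8
Reactants: 14 (4S,5R)-5-[(1S,2E)-2-ethylidene-1-methylcyclopentyl]-4-vinyltetrahydro-2H-pyran-2-one
Product: 15 (3R,4S,5R)-5-[(1S,2E)-2-ethylidene-1-methylcyclopentyl]-3-hydroxy-4-vinyltetrahydro-2H-pyran-2-one
Conditions: KHMDS, THF, −78 °C; 2-(phenylsulfonyl)-3-phenyloxaziridine, −78 °C; aq. NH4Cl
Reagents that add atoms: 2-(phenylsulfonyl)-3-phenyloxaziridine, O=S(=O)(N1OC1c1ccccc1)c1ccccc1
Why: Davis oxidation of the lactone enolate; the oxaziridine should approach C3 anti to the adjacent vinyl group and give the 3,4-trans alcohol.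

Step 9
Reactants: 15 (3R,4S,5R)-5-[(1S,2E)-2-ethylidene-1-methylcyclopentyl]-3-hydroxy-4-vinyltetrahydro-2H-pyran-2-one
Product: 17 (3S,4S,5R)-5-[(1S,2E)-2-ethylidene-1-methylcyclopentyl]-2-oxo-4-vinyltetrahydro-2H-pyran-3-yl acetate, via lactone triflate 16 (not isolated)
Conditions: Tf2O, pyridine, CH2Cl2, −30 °C; then CsOAc, 18-crown-6, PhMe, rt
Reagents that add atoms: caesium acetate, CC(=O)[O-].[Cs+]
Why: SN2 displacement of an α-carbonyl triflate by acetate with inversion turns the 3,4-trans alcohol into the required 3,4-cis acetate; the adjacent carbonyl favours substitution over elimination.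

Step 10
Reactants: 17 (3S,4S,5R)-5-[(1S,2E)-2-ethylidene-1-methylcyclopentyl]-2-oxo-4-vinyltetrahydro-2H-pyran-3-yl acetate
Product: 19 (3S,4R,5R)-4-(hydroxymethyl)-5-[(1S)-1-methyl-2-oxocyclopentyl]-2-oxotetrahydro-2H-pyran-3-yl acetate, via keto aldehyde 18 (not isolated)
Conditions: O3, CH2Cl2–MeOH, −78 °C; Me2S, → rt; concentrate; NaBH(OAc)3, AcOH, PhH, rt
Reagents that add atoms: ozone, O=[O+][O-]
Why: Ozonolysis cleaves both alkenes (ethylidene to the C8a ketone, vinyl to the formyl group) and triacetoxyborohydride then reduces only the aldehyde, so the base-sensitive β-acetoxy aldehyde is not handled.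

Step 11
Reactants: 19 (3S,4R,5R)-4-(hydroxymethyl)-5-[(1S)-1-methyl-2-oxocyclopentyl]-2-oxotetrahydro-2H-pyran-3-yl acetate
Product: 20 [(3S,4R,5R)-3-acetoxy-5-[(1S)-1-methyl-2-oxocyclopentyl]-2-oxotetrahydro-2H-pyran-4-yl]methyl acetate
Conditions: Ac2O, pyridine, DMAP (cat.), CH2Cl2, 0 °C
Reagents that add atoms: acetic anhydride, CC(=O)OC(C)=O
Why: DMAP-catalysed acetylation of the primary alcohol, carried out at once to forestall acyl migration or translactonisation.

Step 12
Reactants: 20 [(3S,4R,5R)-3-acetoxy-5-[(1S)-1-methyl-2-oxocyclopentyl]-2-oxotetrahydro-2H-pyran-4-yl]methyl acetate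
Product: 21 [(3S,4R,5R)-3-acetoxy-5-[(1S)-1-methyl-2-(trifluoromethylsulfonyloxy)cyclopent-2-en-1-yl]-2-oxotetrahydro-2H-pyran-4-yl]methyl acetate
Conditions: Tf2O, 2,6-di-tert-butyl-4-methylpyridine, CH2Cl2, 0 °C → rt
Reagents that add atoms: triflic anhydride, O=S(=O)(OS(=O)(=O)C(F)(F)F)C(F)(F)F
Why: Enol triflate formation under non-basic Stang conditions; only C3a carries α-hydrogens, so one regioisomer forms, and no enolate base meets the acidic α-acetoxy lactone.

Step 13
Reactants: 21 the cyclopentenyl triflate; 22 tert-butyl bromoacetate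
Product: 24 tert-butyl 2-[(5S)-5-[(3R,4R,5S)-5-acetoxy-4-(acetoxymethyl)-6-oxotetrahydro-2H-pyran-3-yl]-5-methylcyclopent-1-en-1-yl]acetate, via Reformatsky reagent 23 (not isolated)
Conditions: 22, Zn dust (TMSCl-activated), THF, rt; then 21, Pd(PPh3)4 (5 mol%), THF, 50 °C
Reagents that add atoms: none
Why: Palladium-catalysed Negishi-type coupling of a Reformatsky reagent with a vinyl triflate; the zinc enolate is too mild to attack the acetates or the lactone.

Step 14
Reactants: 24 the β,γ-unsaturated tert-butyl ester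
Product: 25 tert-butyl 2-diazo-2-[(5S)-5-[(3R,4R,5S)-5-acetoxy-4-(acetoxymethyl)-6-oxotetrahydro-2H-pyran-3-yl]-5-methylcyclopent-1-en-1-yl]acetate
Conditions: p-ABSA, DBU (1.1 equiv), MeCN, 0 °C
Reagents that add atoms: 4-acetamidobenzenesulfonyl azide, CC(=O)Nc1ccc(cc1)S(=O)(=O)N=[N+]=[N-]
Why: Regitz diazo transfer; the allylic α-CH2 of the ester is the most accessible acidic site, and limiting DBU, 0 °C and short contact are meant to spare the hindered α-acetoxy lactone C–H from epimerisation.

Step 15
Reactants: 25 the vinyl diazoacetate; 26 4-methylpenta-1,3-diene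
Product: 28 tert-butyl (1S,3aS)-1-[(3R,4R,5S)-5-acetoxy-4-(acetoxymethyl)-6-oxotetrahydro-2H-pyran-3-yl]-1,4,4-trimethyl-1,2,3,3a,4,7-hexahydroazulene-8-carboxylate (C8=C8a and C5=C6; 3a-H cis to the lactone), via cis-divinylcyclopropane 27 (not isolated)
Conditions: Rh2(DOSP)4 (1 mol%) of the required handedness, 26 (5 equiv), PhCF3, −20 °C → rt, slow addition of 25; then PhMe, 110 °C
Reagents that add atoms: none
Why: Rh2(DOSP)4 converts 25 into a donor/acceptor vinylcarbenoid that cyclopropanates the unsubstituted vinyl terminus of 26 (C8–C7 and C8–C6 formed) with the 2-methylpropenyl group cis to the cyclopentenyl donor, and on heating cyclopropane 27 undergoes Cope rearrangement in which C8–C6 breaks and C3a–C4 forms. The closest known reaction type is the tandem cyclopropanation/Cope rearrangement (formal [4+3] cycloaddition) of rhodium(II) vinylcarbenoids, cycloalkenyl diazoacetates included, with 1,3-dienes, where a cis substituent on the diene terminus slows the Cope step so that heat is needed. The seven-membered ring is closed pericyclically, by [3,3]-sigmatropic ring expansion of the three-membered ring through a boat transition state with both alkenes folded over the cyclopropane. The new stereocentre C3a follows stereospecifically from the cyclopropane configuration (8R,6S), which is set by the carbenoid face that the diene attacks; the handedness of the prolinate catalyst is chosen to give this configuration, so that C4 bonds to C3a on the face of the C1 methyl, away from the lactone. The step needs site selectivity for the monosubstituted alkene, cis cyclopropane diastereoselectivity and cyclopropanation in preference to intramolecular C–H insertion; the first two are intrinsic to donor/acceptor carbenoids and the third is secured by excess diene, slow addition and the deactivated, acyloxy-bearing C–H bonds of the lactone.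

Step 16
Reactants: 28 the hexahydroazulene diene ester
Product: 29 tert-butyl (1S,3aS)-1-[(3R,4R,5S)-5-acetoxy-4-(acetoxymethyl)-6-oxotetrahydro-2H-pyran-3-yl]-1,4,4-trimethyl-1,2,3,3a,4,5,6,7-octahydroazulene-8-carboxylate
Conditions: H2 (1 atm), 10% Pd/C, EtOAc, rt
Reagents that add atoms: none
Why: Heterogeneous catalytic hydrogenation; the cis-disubstituted C5=C6 alkene is reduced while the tetrasubstituted, conjugated C8=C8a alkene should be inert at 1 atm.

Step 17
Reactants: 29 the octahydroazulene tert-butyl ester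
Product: 30 (1S,3aS)-1-[(3R,4R,5S)-5-acetoxy-4-(acetoxymethyl)-6-oxotetrahydro-2H-pyran-3-yl]-1,4,4-trimethyl-1,2,3,3a,4,5,6,7-octahydroazulene-8-carboxylic acid
Conditions: TFA–CH2Cl2 (1:4), 0 °C → rt
Reagents that add atoms: none
Why: Acidolysis of the tert-butyl ester (E1 loss of isobutene) leaves the acetates and the lactone untouched.

Step 18
Reactants: 30 the unsaturated acid
Product: 31 [(3S,4R,5R)-3-acetoxy-5-[(1S,3aS)-8-(hydroxymethyl)-1,4,4-trimethyl-1,2,3,3a,4,5,6,7-octahydroazulen-1-yl]-2-oxotetrahydro-2H-pyran-4-yl]methyl acetate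
Conditions: BH3·THF, THF, 0 °C → rt; MeOH
Reagents that add atoms: none
Why: Chemoselective borane reduction of a carboxylic acid in the presence of esters and a lactone; the tetrasubstituted, electron-poor alkene resists hydroboration.

Step 19
Reactants: 31 the allylic alcohol
Product: 34 CNP0333014.1, (3S,4R,5R)-4-(acetoxymethyl)-5-[(1R,3aR,8aS)-1,4,4-trimethyl-8-methylidenedecahydroazulen-1-yl]-2-oxotetrahydro-2H-pyran-3-yl acetate, via sulfonylhydrazine adduct 32 (not isolated), via allylic diazene 33 (not isolated)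
Conditions: PPh3, DEAD, 2-nitrobenzenesulfonylhydrazide (NBSH), THF, −30 °C → rt
Reagents that add atoms: none
Why: Myers reductive 1,3-transposition: Mitsunobu alkylation of NBSH, loss of sulfinic acid to the allylic diazene and retro-ene loss of N2 move the alkene to C8=CH2 and should deliver hydrogen to C8a on the face of 3a-H, because the opposite face is screened by the C1 methyl and the pseudo-axial C4 methyl, which gives the cis ring fusion.

Compound list
1 | 1-(2-methylcyclopent-1-en-1-yl)ethan-1-one | CC(=O)C1=C(C)CCC1 | starting material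
2 | (S)-1-(2-methylcyclopent-1-en-1-yl)ethan-1-ol | C[C@H](O)C1=C(C)CCC1 | intermediate
3 | but-3-enoic acid | OC(=O)CC=C | starting material
4 | (S)-1-(2-methylcyclopent-1-en-1-yl)ethyl but-3-enoate | C[C@H](OC(=O)CC=C)C1=C(C)CCC1 | intermediate
5 | trimethylsilyl ketene acetal of 4, vinyl cis to the allylic oxygen (not isolated) | C=C/C=C(\O[C@@H](C)C1=C(C)CCC1)O[Si](C)(C)C | intermediate
6 | trimethylsilyl (2R)-2-[(1S,2E)-2-ethylidene-1-methylcyclopentyl]but-3-enoate (not isolated) | C/C=C1\CCC[C@@]1(C)[C@@H](C=C)C(=O)O[Si](C)(C)C | intermediate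
7 | (2R)-2-[(1S,2E)-2-ethylidene-1-methylcyclopentyl]but-3-enoic acid | C/C=C1\CCC[C@@]1(C)[C@@H](C=C)C(=O)O | intermediate
8 | (2R)-2-[(1S,2E)-2-ethylidene-1-methylcyclopentyl]but-3-en-1-ol | C/C=C1\CCC[C@@]1(C)[C@@H](C=C)CO | intermediate
9 | acryloyl chloride | C=CC(=O)Cl | starting material
10 | (2R)-2-[(1S,2E)-2-ethylidene-1-methylcyclopentyl]but-3-en-1-yl acrylate | C/C=C1\CCC[C@@]1(C)[C@@H](C=C)COC(=O)C=C | intermediate
11 | (5R)-5-[(1S,2E)-2-ethylidene-1-methylcyclopentyl]-5,6-dihydro-2H-pyran-2-one | C/C=C1\CCC[C@@]1(C)[C@@H]2COC(=O)C=C2 | intermediate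
12 | vinylmagnesium bromide | C=C[Mg]Br | starting material
13 | trimethylsilyl ketene acetal of 14 (not isolated) | C/C=C1\CCC[C@@]1(C)[C@@H]2COC(O[Si](C)(C)C)=C[C@H]2C=C | intermediate
14 | (4S,5R)-5-[(1S,2E)-2-ethylidene-1-methylcyclopentyl]-4-vinyltetrahydro-2H-pyran-2-one (4,5-trans) | C/C=C1\CCC[C@@]1(C)[C@@H]2COC(=O)C[C@H]2C=C | intermediate
15 | (3R,4S,5R)-5-[(1S,2E)-2-ethylidene-1-methylcyclopentyl]-3-hydroxy-4-vinyltetrahydro-2H-pyran-2-one (3,4-trans) | C/C=C1\CCC[C@@]1(C)[C@@H]2COC(=O)[C@H](O)[C@H]2C=C | intermediate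
16 | (3R)-triflate of 15 (not isolated) | C/C=C1\CCC[C@@]1(C)[C@@H]2COC(=O)[C@H](OS(=O)(=O)C(F)(F)F)[C@H]2C=C | intermediate
17 | (3S,4S,5R)-5-[(1S,2E)-2-ethylidene-1-methylcyclopentyl]-2-oxo-4-vinyltetrahydro-2H-pyran-3-yl acetate (3,4-cis) | C/C=C1\CCC[C@@]1(C)[C@@H]2COC(=O)[C@@H](OC(C)=O)[C@H]2C=C | intermediate
18 | (3S,4S,5R)-4-formyl-5-[(1S)-1-methyl-2-oxocyclopentyl]-2-oxotetrahydro-2H-pyran-3-yl acetate (not isolated) | O=C1CCC[C@@]1(C)[C@@H]2COC(=O)[C@@H](OC(C)=O)[C@H]2C=O | intermediate
19 | (3S,4R,5R)-4-(hydroxymethyl)-5-[(1S)-1-methyl-2-oxocyclopentyl]-2-oxotetrahydro-2H-pyran-3-yl acetate | O=C1CCC[C@@]1(C)[C@@H]2COC(=O)[C@@H](OC(C)=O)[C@H]2CO | intermediate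
20 | [(3S,4R,5R)-3-acetoxy-5-[(1S)-1-methyl-2-oxocyclopentyl]-2-oxotetrahydro-2H-pyran-4-yl]methyl acetate | O=C1CCC[C@@]1(C)[C@@H]2COC(=O)[C@@H](OC(C)=O)[C@H]2COC(C)=O | intermediate
21 | [(3S,4R,5R)-3-acetoxy-5-[(1S)-1-methyl-2-(trifluoromethylsulfonyloxy)cyclopent-2-en-1-yl]-2-oxotetrahydro-2H-pyran-4-yl]methyl acetate | O=S(=O)(OC1=CCC[C@@]1(C)[C@@H]2COC(=O)[C@@H](OC(C)=O)[C@H]2COC(C)=O)C(F)(F)F | intermediate
22 | tert-butyl bromoacetate | CC(C)(C)OC(=O)CBr | starting material
23 | (2-tert-butoxy-2-oxoethyl)zinc bromide (not isolated) | CC(C)(C)OC(=O)C[Zn]Br | intermediate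
24 | tert-butyl 2-[(5S)-5-[(3R,4R,5S)-5-acetoxy-4-(acetoxymethyl)-6-oxotetrahydro-2H-pyran-3-yl]-5-methylcyclopent-1-en-1-yl]acetate | CC(C)(C)OC(=O)CC1=CCC[C@@]1(C)[C@@H]2COC(=O)[C@@H](OC(C)=O)[C@H]2COC(C)=O | intermediate
25 | tert-butyl 2-diazo-2-[(5S)-5-[(3R,4R,5S)-5-acetoxy-4-(acetoxymethyl)-6-oxotetrahydro-2H-pyran-3-yl]-5-methylcyclopent-1-en-1-yl]acetate | CC(C)(C)OC(=O)C(=[N+]=[N-])C1=CCC[C@@]1(C)[C@@H]2COC(=O)[C@@H](OC(C)=O)[C@H]2COC(C)=O | intermediate
26 | 4-methylpenta-1,3-diene | C=CC=C(C)C | starting material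
27 | tert-butyl (1R,2S)-1-[the cyclopentenyl group of 25]-2-(2-methylprop-1-en-1-yl)cyclopropane-1-carboxylate, alkenyl cis to cyclopentenyl (not isolated) | CC(C)(C)OC(=O)[C@@]1(C[C@H]1C=C(C)C)C2=CCC[C@@]2(C)[C@@H]3COC(=O)[C@@H](OC(C)=O)[C@H]3COC(C)=O | intermediate
28 | tert-butyl (1S,3aS)-1-[(3R,4R,5S)-5-acetoxy-4-(acetoxymethyl)-6-oxotetrahydro-2H-pyran-3-yl]-1,4,4-trimethyl-1,2,3,3a,4,7-hexahydroazulene-8-carboxylate | CC(C)(C)OC(=O)C1=C2[C@@H](CC[C@@]2(C)[C@@H]3COC(=O)[C@@H](OC(C)=O)[C@H]3COC(C)=O)C(C)(C)C=CC1 | intermediate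
29 | tert-butyl (1S,3aS)-1-[(3R,4R,5S)-5-acetoxy-4-(acetoxymethyl)-6-oxotetrahydro-2H-pyran-3-yl]-1,4,4-trimethyl-1,2,3,3a,4,5,6,7-octahydroazulene-8-carboxylate | CC(C)(C)OC(=O)C1=C2[C@@H](CC[C@@]2(C)[C@@H]3COC(=O)[C@@H](OC(C)=O)[C@H]3COC(C)=O)C(C)(C)CCC1 | intermediate
30 | the corresponding octahydroazulene-8-carboxylic acid | OC(=O)C1=C2[C@@H](CC[C@@]2(C)[C@@H]3COC(=O)[C@@H](OC(C)=O)[C@H]3COC(C)=O)C(C)(C)CCC1 | intermediate
31 | the corresponding 8-(hydroxymethyl)octahydroazulene (allylic alcohol) | OCC1=C2[C@@H](CC[C@@]2(C)[C@@H]3COC(=O)[C@@H](OC(C)=O)[C@H]3COC(C)=O)C(C)(C)CCC1 | intermediate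
32 | N-allyl-N-(2-nitrophenylsulfonyl)hydrazine from 31 (not isolated) | NN(CC1=C2[C@@H](CC[C@@]2(C)[C@@H]3COC(=O)[C@@H](OC(C)=O)[C@H]3COC(C)=O)C(C)(C)CCC1)S(=O)(=O)c4ccccc4[N+](=O)[O-] | intermediate
33 | allylic diazene from 32 (not isolated) | N=NCC1=C2[C@@H](CC[C@@]2(C)[C@@H]3COC(=O)[C@@H](OC(C)=O)[C@H]3COC(C)=O)C(C)(C)CCC1 | intermediate
34 | CNP0333014.1, (3S,4R,5R)-4-(acetoxymethyl)-5-[(1R,3aR,8aS)-1,4,4-trimethyl-8-methylidenedecahydroazulen-1-yl]-2-oxotetrahydro-2H-pyran-3-yl acetate | C=C1CCCC(C)(C)[C@@H]2CC[C@@](C)([C@@H]3COC(=O)[C@@H](OC(C)=O)[C@H]3COC(C)=O)[C@H]12 | target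

Total step count: 19. Longest linear sequence: 19 steps (from 1).

Steps most likely to fail

Step 15. The bulky tert-butyl ester and the hindered donor may weaken catalyst control, and the C1 centre may oppose it, so the diene could attack the wrong carbenoid face; the hindered cyclopropane may also decompose before it rearranges. Fallback, setting out from 25 and 26: decompose 25 with achiral Rh2(esp)2 at −40 °C without heating, isolate the two cis-divinylcyclopropanes, and separate 27 from its (1S,2R) cyclopropane diastereomer F6 by chromatography. Pure 27 is then heated in xylene at 130–140 °C; the Cope step is stereospecific, so stereocontrol rests on separation, not on the catalyst. The fallback returns to the route at 28.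

Step 19. Hydrogen may be delivered to the other face of C8a (trans fusion), or the Mitsunobu alkylation may stall at the hindered allylic carbinol. Fallback, setting out from 31: methyl chloroformate and pyridine give the allylic methyl carbonate F7. Palladium-catalysed formate hydrogenolysis (Pd(OAc)2, n-Bu3P, HCO2NH4, THF; Tsuji–Mandai) then passes hydride from palladium to the more substituted allyl terminus C8a on the metal-bearing, less hindered face and leaves the exocyclic methylene. The fallback returns at 34.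

Step 3. The dienolate of the but-3-enoate may form without geometric control, a boat transition state may compete, or the ester may isomerise to the crotonate; each erodes the configuration of the methine next to C1. Fallback, setting out from 2: 4-(phenylselanyl)butanoic acid F1 (from γ-butyrolactone and sodium benzeneselenolate) is coupled with 2 (DCC, DMAP) to give the selenide ester F2, an ordinary alkyl ester whose E(O)-enolate forms reliably with LDA in THF. Ireland–Claisen rearrangement gives the selenide acid F3 and LiAlH4 reduction gives the selenide alcohol F4. Oxidation with H2O2 in the presence of pyridine gives the selenoxide F5, whose syn elimination unveils the vinyl group. The fallback returns at 8.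

Further compounds
F1 | step 3 | 4-(phenylselanyl)butanoic acid | OC(=O)CCC[Se]c1ccccc1
F2 | step 3 | (S)-1-(2-methylcyclopent-1-en-1-yl)ethyl 4-(phenylselanyl)butanoate | C[C@H](OC(=O)CCC[Se]c1ccccc1)C2=C(C)CCC2
F3 | step 3 | (2R)-2-[(1S,2E)-2-ethylidene-1-methylcyclopentyl]-4-(phenylselanyl)butanoic acid | C/C=C1\CCC[C@@]1(C)[C@@H](CC[Se]c2ccccc2)C(=O)O
F4 | step 3 | (2R)-2-[(1S,2E)-2-ethylidene-1-methylcyclopentyl]-4-(phenylselanyl)butan-1-ol | C/C=C1\CCC[C@@]1(C)[C@@H](CC[Se]c2ccccc2)CO
F5 | step 3 | (2R)-2-[(1S,2E)-2-ethylidene-1-methylcyclopentyl]-4-(phenylseleninyl)butan-1-ol | C/C=C1\CCC[C@@]1(C)[C@@H](CC[Se](=O)c2ccccc2)CO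
F6 | step 15 | (1S,2R) cyclopropane diastereomer of 27 | CC(C)(C)OC(=O)[C@]1(C[C@@H]1C=C(C)C)C2=CCC[C@@]2(C)[C@@H]3COC(=O)[C@@H](OC(C)=O)[C@H]3COC(C)=O
F7 | step 19 | allylic methyl carbonate of 31 | COC(=O)OCC1=C2[C@@H](CC[C@@]2(C)[C@@H]3COC(=O)[C@@H](OC(C)=O)[C@H]3COC(C)=O)C(C)(C)CCC1
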